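**Retrosynthetic overview**
- Feature: on ring B the C3 and C5 methyls flank the ester oxygen O4, and these two carbons lie para and ortho to the C6 hydroxyl, exactly where electrophilic bromination goes.
- Key disconnection: C3–CH3 and C5–CH3 are cut together, leading back to the ring-B 3,5-dibromo depside 9 and trimethylboroxine 10 (twofold Suzuki–Miyaura methylation).
- 9 comes from dibromination of depside 7, and 7 from the ester bond C(=O)–O4 between acid 4 and the unflanked C4 hydroxyl of methyl orsellinate 5.
- Acid 4 comes from atraric acid 1 by 4′-O-methylation, chlorination at C3′ and saponification.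
- No ring is formed: both benzene rings are bought.

Key step: step 6

Remark: the target has no stereocentre and no configurationally stable axis, so "single enantiomer" is taken to mean the one achiral compound drawn; no stereocontrol is needed.
Remark on numbering (that of the target, used for all compounds): ring B has CO2CH3 on C1, CH3 on C2, the ester oxygen on C4 and OH on C6. Ring A has the carbonyl on C1′, CH3 on C2′, Cl on C3′, OCH3 on C4′, CH3 on C5′ and OH on C6′.

Step 1
Reactants: 1 methyl 4,6-dihydroxy-2,5-dimethylbenzoate (atraric acid, usually written methyl 2,4-dihydroxy-3,6-dimethylbenzoate)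
Product: 2 methyl 6-hydroxy-4-methoxy-2,5-dimethylbenzoate
Conditions: MeI (1.1 equiv), K2CO3, acetone, reflux
Reagents that add atoms: iodomethane, CI
Why: Williamson ether synthesis; the C4′ hydroxyl is the more acidic, unchelated phenol, whereas the C6′ hydroxyl is hydrogen-bonded to the ester carbonyl, so one equivalent of iodomethane should alkylate O4′ only.

Step 2
Reactants: 2 methyl 6-hydroxy-4-methoxy-2,5-dimethylbenzoate
Product: 3 methyl 3-chloro-6-hydroxy-4-methoxy-2,5-dimethylbenzoate
Conditions: SO2Cl2 (1.05 equiv), CH2Cl2, 0 °C to rt, dark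
Reagents that add atoms: sulfuryl chloride, O=S(=O)(Cl)Cl
Why: Electrophilic aromatic chlorination; C3′ is the only unsubstituted ring carbon and is activated para to the C6′ hydroxyl and ortho to the C4′ methoxy group, so ionic chlorination should be regiospecific.

Step 3
Reactants: 3 methyl 3-chloro-6-hydroxy-4-methoxy-2,5-dimethylbenzoate
Product: 4 3-chloro-6-hydroxy-4-methoxy-2,5-dimethylbenzoic acid
Conditions: KOH (excess), DMSO–H2O (4:1), 80 °C; then 2 M HCl, 0 °C
Reagents that add atoms: potassium hydroxide, [K+].[OH-]
Why: Saponification of a di-ortho-substituted benzoate by poorly solvated hydroxide in aqueous DMSO; the dianion resists decarboxylation and is protonated only in the cold.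

Step 4
Reactants: 4 3-chloro-6-hydroxy-4-methoxy-2,5-dimethylbenzoic acid; 5 methyl 4,6-dihydroxy-2-methylbenzoate (methyl orsellinate, usually written methyl 2,4-dihydroxy-6-methylbenzoate)
Product: 7 methyl 4-[(3-chloro-6-hydroxy-4-methoxy-2,5-dimethylbenzoyl)oxy]-6-hydroxy-2-methylbenzoate (depside), via mixed trifluoroacetic anhydride 6 (not isolated)
Conditions: (CF3CO)2O (3 equiv), toluene, rt; aq. NaHCO3 work-up
Reagents that add atoms: none
Why: Depside esterification through a mixed trifluoroacetic anhydride (acylium-type acyl transfer); the electron-rich di-ortho-substituted acid ionises readily, the C4 hydroxyl of 5 is the only unchelated phenol and has no ortho substituent, and the C6′ hydroxyl of 4 is held in a hydrogen bond to its own carbonyl.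

Step 5
Reactants: 7 methyl 4-[(3-chloro-6-hydroxy-4-methoxy-2,5-dimethylbenzoyl)oxy]-6-hydroxy-2-methylbenzoate
Product: 9 methyl 3,5-dibromo-4-[(3-chloro-6-hydroxy-4-methoxy-2,5-dimethylbenzoyl)oxy]-6-hydroxy-2-methylbenzoate (ring-B dibromo depside), via C3-monobromo depside 8 (not isolated)
Conditions: Br2 (2.3 equiv), NaOAc, AcOH, rt to 45 °C, dark
Reagents that add atoms: bromine, BrBr
Why: Electrophilic aromatic bromination; C3 (para to the C6 hydroxyl, expected to react first) and C5 (ortho to it) are the only unsubstituted ring carbons in the molecule and both are also ortho to O4, ring A is fully substituted, and the acetate buffer takes up HBr.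

Step 6
Reactants: 9 methyl 3,5-dibromo-4-[(3-chloro-6-hydroxy-4-methoxy-2,5-dimethylbenzoyl)oxy]-6-hydroxy-2-methylbenzoate; 10 trimethylboroxine
Product: 13 methyl 4-[(3-chloro-6-hydroxy-4-methoxy-2,5-dimethylbenzoyl)oxy]-6-hydroxy-2,3,5-trimethylbenzoate (target), via 5-bromo-3-methyl depside 11 (not isolated), via 3-bromo-5-methyl depside 12 (not isolated)
Conditions: 10 (2.5 equiv), PdCl2(dppf)·CH2Cl2 (10 mol %), anhydrous K2CO3 (6 equiv), 1,4-dioxane, 100 °C, sealed tube, Ar; cold 1 M HCl work-up
Reagents that add atoms: trimethylboroxine (10), CB1OB(C)OB(C)O1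
Why: Pd(0) should insert into each ring-B C–Br bond, the carbonate-activated boroxine should pass a methyl group to palladium, and reductive elimination should form C3–CH3 and C5–CH3 in turn, so that either mono-methylated bromide (11 or 12) leads on to 13. The closest known reaction type is the Suzuki–Miyaura methylation of ortho-substituted aryl bromides and free bromophenols with trimethylboroxine. No ring is closed and no stereocentre is created. The selectivity needed is C–Br over C3′–Cl; it rests on the much faster oxidative addition of aryl bromides at a bisphosphine–palladium catalyst of modest activity, and on the chloride being flanked by CH3 and OCH3 and para to the ring-A phenoxide that forms under the base. The depside ester should survive because its carbonyl is shielded by the C2′ methyl and the C6′ oxygen and because the anhydrous carbonate medium contains no hydroxide or alkoxide.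

**Compound list**
1 | methyl 4,6-dihydroxy-2,5-dimethylbenzoate (atraric acid) | COC(=O)c1c(C)cc(O)c(C)c1O | starting material
2 | methyl 6-hydroxy-4-methoxy-2,5-dimethylbenzoate | COC(=O)c1c(C)cc(OC)c(C)c1O | intermediate
3 | methyl 3-chloro-6-hydroxy-4-methoxy-2,5-dimethylbenzoate | COC(=O)c1c(C)c(Cl)c(OC)c(C)c1O | intermediate
4 | 3-chloro-6-hydroxy-4-methoxy-2,5-dimethylbenzoic acid | OC(=O)c1c(C)c(Cl)c(OC)c(C)c1O | intermediate
5 | methyl 4,6-dihydroxy-2-methylbenzoate (methyl orsellinate) | COC(=O)c1c(C)cc(O)cc1O | starting material
6 | 3-chloro-6-hydroxy-4-methoxy-2,5-dimethylbenzoic trifluoroacetic anhydride (mixed anhydride, not isolated) | O=C(OC(=O)C(F)(F)F)c1c(C)c(Cl)c(OC)c(C)c1O | intermediate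
7 | methyl 4-[(3-chloro-6-hydroxy-4-methoxy-2,5-dimethylbenzoyl)oxy]-6-hydroxy-2-methylbenzoate | COC(=O)c1c(C)cc(OC(=O)c2c(C)c(Cl)c(OC)c(C)c2O)cc1O | intermediate
8 | methyl 3-bromo-4-[(3-chloro-6-hydroxy-4-methoxy-2,5-dimethylbenzoyl)oxy]-6-hydroxy-2-methylbenzoate (not isolated) | COC(=O)c1c(C)c(Br)c(OC(=O)c2c(C)c(Cl)c(OC)c(C)c2O)cc1O | intermediate
9 | methyl 3,5-dibromo-4-[(3-chloro-6-hydroxy-4-methoxy-2,5-dimethylbenzoyl)oxy]-6-hydroxy-2-methylbenzoate | COC(=O)c1c(C)c(Br)c(OC(=O)c2c(C)c(Cl)c(OC)c(C)c2O)c(Br)c1O | intermediate
10 | trimethylboroxine | CB1OB(C)OB(C)O1 | starting material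
11 | methyl 5-bromo-4-[(3-chloro-6-hydroxy-4-methoxy-2,5-dimethylbenzoyl)oxy]-6-hydroxy-2,3-dimethylbenzoate (not isolated) | COC(=O)c1c(C)c(C)c(OC(=O)c2c(C)c(Cl)c(OC)c(C)c2O)c(Br)c1O | intermediate
12 | methyl 3-bromo-4-[(3-chloro-6-hydroxy-4-methoxy-2,5-dimethylbenzoyl)oxy]-6-hydroxy-2,5-dimethylbenzoate (not isolated) | COC(=O)c1c(C)c(Br)c(OC(=O)c2c(C)c(Cl)c(OC)c(C)c2O)c(C)c1O | intermediate
13 | methyl 4-[(3-chloro-6-hydroxy-4-methoxy-2,5-dimethylbenzoyl)oxy]-6-hydroxy-2,3,5-trimethylbenzoate | COC(=O)c1c(C)c(C)c(OC(=O)c2c(C)c(Cl)c(OC)c(C)c2O)c(C)c1O | target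

Total step count: 6
Longest linear sequence: 6 steps (1 → 2 → 3 → 4 → 7 → 9 → 13); 5 and 10 are bought.

**Steps most likely to fail**

Step 6 (twofold methylation). Oxidative addition into the electron-rich, di-ortho-substituted phenoxide ring may be slow, so the coupling may stop after one methyl group or drift into hydrodebromination. Prolonged heating with base may also cleave the depside ester through the ring-A phenoxide. The fallback masks both phenols before the coupling. Setting out from 9, chloromethyl methyl ether and K2CO3 in DMF should give the bis(methoxymethyl) ether of the dibromo depside F1. The same Suzuki–Miyaura methylation with 10 (PdCl2(dppf), K2CO3, dioxane, 100 °C), now on a neutral arene that cannot form a phenoxide, should give the bis(methoxymethyl) ether of the target F2. Treatment with 3 M HCl in THF at 40 °C should then remove both acetals and come back to the route at 13.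

Step 5 (dibromination). The second bromination, at C5 between O4 and the chelated hydroxyl on a ring that already carries one bromine and two acyl-type groups, may stall. Forcing it may cause ipso attack or oxidation on the fully substituted ring-A phenol, or benzylic bromination. The fallback puts the halogens on before the ester is made. Setting out from 5, bromine in acetic acid at rt should give methyl 3,5-dibromo-4,6-dihydroxy-2-methylbenzoate F3, since the free resorcinol brominates far more readily than the depside. Acylation of its C4 hydroxyl by acid 4 with trifluoroacetic anhydride in toluene, through mixed anhydride 6, then comes back to the route at 9. This order means esterifying a phenol flanked by two bromines, which is why it is only the reserve; the small, linear acylium-type electrophile should still reach it.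

Step 4 (esterification). Activation of the free hydroxy acid may be diverted into self-acylation through the C6′ hydroxyl, trifluoroacetylation of 5 without acyl transfer, C-acylation of ring B, or decarboxylation of 4 in the acidic medium. The fallback protects the ring-A phenol and runs the acyl transfer under basic conditions. Setting out from 3, benzyl bromide and K2CO3 in DMF at 70 °C should give methyl 6-(benzyloxy)-3-chloro-4-methoxy-2,5-dimethylbenzoate F4. KOH in aqueous DMSO at 90 °C should give 6-(benzyloxy)-3-chloro-4-methoxy-2,5-dimethylbenzoic acid F5. Oxalyl chloride with catalytic DMF in CH2Cl2 should give 6-(benzyloxy)-3-chloro-4-methoxy-2,5-dimethylbenzoyl chloride F6. Reaction of this with 5 and K2CO3 in refluxing acetone (the C4 phenoxide is the more acidic and unhindered one) should give the O-benzyl depside F7. Hydrogenolysis (H2, Pd/C, EtOAc, no base, stopped at full conversion so that the aryl chloride is kept) comes back to the route at 7.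

**Further compounds**
F1 | step 6 | methyl 3,5-dibromo-4-{[3-chloro-4-methoxy-6-(methoxymethoxy)-2,5-dimethylbenzoyl]oxy}-6-(methoxymethoxy)-2-methylbenzoate | COC(=O)c1c(C)c(Br)c(OC(=O)c2c(C)c(Cl)c(OC)c(C)c2OCOC)c(Br)c1OCOC
F2 | step 6 | methyl 4-{[3-chloro-4-methoxy-6-(methoxymethoxy)-2,5-dimethylbenzoyl]oxy}-6-(methoxymethoxy)-2,3,5-trimethylbenzoate | COC(=O)c1c(C)c(C)c(OC(=O)c2c(C)c(Cl)c(OC)c(C)c2OCOC)c(C)c1OCOC
F3 | step 5 | methyl 3,5-dibromo-4,6-dihydroxy-2-methylbenzoate | COC(=O)c1c(C)c(Br)c(O)c(Br)c1O
F4 | step 4 | methyl 6-(benzyloxy)-3-chloro-4-methoxy-2,5-dimethylbenzoate | COC(=O)c1c(C)c(Cl)c(OC)c(C)c1OCc1ccccc1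
F5 | step 4 | 6-(benzyloxy)-3-chloro-4-methoxy-2,5-dimethylbenzoic acid | OC(=O)c1c(C)c(Cl)c(OC)c(C)c1OCc1ccccc1
F6 | step 4 | 6-(benzyloxy)-3-chloro-4-methoxy-2,5-dimethylbenzoyl chloride | O=C(Cl)c1c(C)c(Cl)c(OC)c(C)c1OCc1ccccc1
F7 | step 4 | methyl 4-{[6-(benzyloxy)-3-chloro-4-methoxy-2,5-dimethylbenzoyl]oxy}-6-hydroxy-2-methylbenzoate | COC(=O)c1c(C)cc(OC(=O)c2c(C)c(Cl)c(OC)c(C)c2OCc2ccccc2)cc1O
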